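(The constants used here belong to no real substance.)

I wanted target, and target forms when intermediate meets partner.

    substrate → intermediate (k1 = 1.0 s⁻¹)
    2 intermediate → homo product (k2 = 160 M⁻¹ s⁻¹)
    target → over-reaction product (k3 = 0.016 s⁻¹)
    partner + intermediate → target (k4 = 110 M⁻¹ s⁻¹)

| flask | substrate | partner | time | remark |
|---|---|---|---|---|
| alpha | 5.0 mM | 5.00 mM (fed, over 9.60 s) | 12 s | all but partner at the start; partner goes in evenly over 9.60 s, the run ends at 12 s |
| eta | 5.0 mM | 5.00 mM | 12 s | a closed flask charged with all of it at once and left for 12 s |
| gamma | 5.0 mM (fed, over 9.60 s) | 5.00 mM | 12 s | a stirred flask in which substrate is dosed at a steady rate over 9.60 s without added volume, worked up at 12 s |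
| delta | 5.0 mM | 5.00 mM |  | one stirred flow tank at steady state, fed with the mixture as stated, mean residence time 12 s |

- the set-up with the highest amount of target at the outlet or at the end, in percent of the substrate put in ("none" if the first two lie within 2 percentage points) (alpha / eta / gamma / delta / none)
- amount of target at the outlet or at the end, in percent of the substrate put in, alpha
- amount of target at the outlet or at the end, in percent of the substrate put in, eta
- amount of target at the outlet or at the end, in percent of the substrate put in, gamma
- amount of target at the outlet or at the end, in percent of the substrate put in, delta

- percent here means substrate units held: one homo product counts as two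
- two of one species on the left: rate k times its square, two consumed each time
- the stated concentrations are those of everything mixed, before any reaction; amounts are the same in each set-up
- the feed brings no volume worth counting
- run time (alpha): 12 s

**The fork.** Intermediate has two exits. Partner removes it at 110 M⁻¹ s⁻¹ times partner times intermediate. The homo step removes it at two times 160 M⁻¹ s⁻¹ times intermediate squared. I called the partner exit's rate over both exits' rates the target share, S, which the field calls selectivity. More partner raises S, and more intermediate lowers it. Of the four set-ups, I reckoned gamma by hand.

**First round.** In gamma, the half-life of substrate by step one alone was 0.69 s, shorter than the dosing time of 9.60 s. So intermediate was made about as fast as substrate was dosed, at a rate F of 0.521 mM s⁻¹. I first let partner, at its charge, carry F away. That put intermediate at 0.947 mM and S at 64.5%.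

**Second round.** I put that answer back. In gamma, partner taken midway through the dosing stood at 3.39 mM. The partner exit carried S times F, so intermediate came to 0.901 mM. The target share, partner exit over both exits with the first answer put back, was 56.4%. The half-life of target, 43 s, is longer than the run of 12 s, so I charged a mean age of 6.00 s. That kept 90.8% of it, and gamma came to 51.2%.

**The forecast.** It named gamma and gave 18% for alpha, 45% for eta, 56% for gamma and 39% for delta. Its ground was this: “Dosing substrate keeps the intermediate low”. My gamma figure was lower than its 56%.

**The flasks.** Alpha gave 20.4%, eta 44.7%, gamma 50.9% and delta 38.9%, so gamma held the most target. At the end of gamma, target and over-reaction product together held 55.7%, homo product 33.4%, and intermediate still held 9.93%. Of what had left intermediate in gamma, the partner exit had taken 62.5%, against my share of 56.4%.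

**A neighbour.** The neighbour flask was gamma with 2.0 mM of substrate. Its F was 0.208 mM s⁻¹. The first round gave intermediate 0.379 mM and S 81.9%. The second round took partner at 4.18 mM and intermediate at 0.371 mM, which gave S 79.5%. With the same ageing, that made 72.2% target. The neighbour flask ended with 67.6% target.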